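Count the amounts first. Each protic impurity that reacts takes one starting material away for good, while the reversible step only parks starting material as product, two to each product.

| setting | oak | cedar | flask |
|---|---|---|---|
| starting material | 0.14 M | 0.21 M | 0.28 M |
| protic impurity | 0.056 M | 0.056 M | 0.0560 M |
| remark | run made earlier | run made earlier |  |
| time |  |  | 2.0 h |

| oak: time / h | oak: product / % | cedar: time / h | cedar: product / % |
|---|---|---|---|
| 0.133 | 17.7 | 0.133 | 23.8 |
| 0.200 | 21.9 | 0.200 | 29.9 |
| 0.333 | 27.0 | 0.333 | 35.6 |
| 0.500 | 29.4 | 0.500 | 36.0 |
| 1.00 | 26.7 | 1.00 | 33.9 |
| 1.33 | 25.5 | 1.33 | 33.5 |
| 2.50 | 21.0 | 2.50 | 31.1 |

(each reading ± 0.5 percentage points)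

1. time, not beyond 2.0 h, at which the flask holds most product
2. the amount of product, in percent of the starting material charged, at that time
3. earliest time at which at least nineteen twentieths of that best amount are there
4. latest time at which they still are

- percentages count the starting material that a species holds: one product counts as two
- steps under discussion: 2 starting material <-> product; starting material + protic impurity -> quenched substrate

Divide the charge of protic impurity by the charge of starting material. In the flask this gives 20.0%. Call it the toll, the share of the charge that the quench has taken once the protic impurity is gone. In the flask the protic impurity is the limiting reagent of the quench, with less of it charged than starting material.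

Now run the earlier flasks slowly. In the first instants product climbs: at 0.133 h oak reads 17.7% and cedar 23.8%. In the middle both read highest at 0.500 h, oak 29.4% and cedar 36.0%. Then both sag. Oak loses 8.4 percentage points by its last reading and cedar 4.9 points, a smaller fall. Their tolls are 40.0% and 26.7%.

So treat the quench as a correction. Take the toll off the charge and split the rest by the balance of the reversible step. Suppose cedar has paid its toll at 2.50 h. Its reading then gives [product] over the square of [starting material] as 4.15 /M, a reading with its scatter. Split the flask's remainder by that value, and my late level for the flask is 39.0% product.

The forecast relaxes to 38.5% instead. It puts the top at 42.5% near 0.6 h, with the window from 0.34 h to 1.1 h. Its ground: “Both runs rise quickly, peak, then sag as the impurity eats starting material released from product.”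

The flask tops at 41.9% at 0.538 h and keeps the share of that asked for from 0.305 h to 1.18 h, each inside the forecast's range.

    2 starting material ⇌ product (K = 3.80 /M, k = 0.00208 /M/s)
    starting material + protic impurity → quenched substrate (k = 0.00376 /M/s)

At 2.00 h the reversible step, taken by itself and counted both ways together, relaxes in the flask with a half-life of 0.126 h, short against the time allowed and shorter than the 0.43 h half-life of the protic impurity by the quench. At 20.0 h the flask holds 20.0% quenched substrate against its toll of 20.0%, with 37.8% product. With 0.48 M starting material the toll falls to 11.7% and the same split gives 52.1% product; that neighbour flask holds 11.6% quenched substrate and 51.0% product at 2.00 h.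

The numbers in the tables stem from a simulated flask on assumed constants; noise was put on by code.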